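**Strategy.** The plan disconnects ring C, the cyclopentenone of the 5-8-5 skeleton, at two bonds: its enone C=C (CH=C–iPr) and the bond between its two quaternary carbons, C(CH3) flanked by both ring ketones and the carbon that carries the ether bridge. Both form in one base-mediated Michael/aldol-condensation cascade. The feature exploited is the ether oxygen spanning ring B: in the precursor, a spiro 6-isobutyryl-2,3-dihydro-4H-pyran-4-one on ring A that also carries a 2-methyl-1,3-diketone, this oxygen already links ring A to the electrophilic carbon, so the diketone carbon attacks through a six-membered transition state, closing ring B; the resulting 1,4-diketone then closes ring C.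

Key step: step 10

Assumption 1: the (R)-configured dibromo-binaphthol is taken to direct crotyl transfer to the Re face of the bromoenone carbonyl (bromoalkenyl carbon as the large substituent); if the opposite sense operates, the (S)-catalyst is used.
Assumption 2: 1,3-diketones are drawn as keto tautomers; their methine carbon is labile and carries no configuration until the key step defines it.

**Step 1**
Reactants: 1 3-ethoxycyclopent-2-en-1-one; 2 tributyl(methoxymethyl)stannane
Product: 3 3-(methoxymethyl)cyclopent-2-en-1-one
Conditions: 2, n-BuLi, THF, −78 °C; 1, −78 °C; then 1 M HCl, 0 °C → rt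
Reagents that add atoms: water, O
Why: Tin–lithium exchange gives methoxymethyllithium, which adds 1,2 to the vinylogous ester, and acid then hydrolyses the enol ether with loss of the tertiary hydroxyl (Stork–Danheiser alkylative enone transposition); no stereocenter is formed.

**Step 2**
Reactants: 3 3-(methoxymethyl)cyclopent-2-en-1-one
Product: 4 2-bromo-3-(methoxymethyl)cyclopent-2-en-1-one
Conditions: Br2, CH2Cl2, 0 °C; then Et3N, 0 °C → rt
Reagents that add atoms: bromine, BrBr
Why: Bromine adds across the enone and triethylamine removes HBr through the acidic α-proton (bromination–dehydrobromination to the α-bromoenone); no stereocenter is formed.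

**Step 3**
Reactants: 5 (Z)-but-2-ene; 6 tripropan-2-yl borate
Product: 7 dipropan-2-yl [(2Z)-but-2-en-1-yl]boronate
Conditions: n-BuLi, KOt-Bu, THF, −78 → −50 °C; 6, −78 °C; then HCl (2 equiv, Et2O), −78 °C → rt
Reagents that add atoms: none
Why: The n-BuLi/KOt-Bu superbase metalates an allylic methyl of the alkene with retention of the Z geometry at low temperature, and borylation followed by acid release of the ate complex gives the (Z)-crotylboronate (allylic metalation–borylation).

**Step 4**
Reactants: 4 2-bromo-3-(methoxymethyl)cyclopent-2-en-1-one; 7 dipropan-2-yl [(2Z)-but-2-en-1-yl]boronate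
Product: 8 (1R)-2-bromo-1-[(2S)-but-3-en-2-yl]-3-(methoxymethyl)cyclopent-2-en-1-ol
Conditions: (R)-3,3'-dibromo-1,1'-bi-2-naphthol (15 mol%), PhCF3/PhMe (3:1), −35 °C; H2O work-up
Reagents that add atoms: none
Why: Diol-catalysed asymmetric crotylboration of a ketone: exchange of one isopropoxy group for the chiral diol gives a more Lewis acidic boronate that reacts through a closed chair Zimmerman–Traxler transition state with the bromoalkenyl carbon pseudo-equatorial and the (Z)-methyl axial, which sets the carbinol and methyl-bearing carbons together in the syn relationship needed, while the diol selects the Re face of the carbonyl.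

**Step 5**
Reactants: 8 (1R)-2-bromo-1-[(2S)-but-3-en-2-yl]-3-(methoxymethyl)cyclopent-2-en-1-ol
Product: 9 {[(1R)-2-bromo-1-[(2S)-but-3-en-2-yl]-3-(methoxymethyl)cyclopent-2-en-1-yl]oxy}(triethyl)silane
Conditions: Et3SiOTf, 2,6-lutidine, CH2Cl2, −78 → 0 °C
Reagents that add atoms: triethylsilyl trifluoromethanesulfonate, CC[Si](CC)(CC)OS(=O)(=O)C(F)(F)F
Why: Silyl triflate silylation of the hindered tertiary alcohol (silyl ether protection) keeps the hydroxyl from being deprotonated in the later carbanion steps and from closing onto the side-chain diketone before the pyranone is wanted.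

**Step 6**
Reactants: 9 the triethylsilyl ether from step 5; 10 N-methoxy-N-methylpropanamide
Product: 11 1-[(5R)-5-[(2S)-but-3-en-2-yl]-2-(methoxymethyl)-5-(triethylsilyloxy)cyclopent-1-en-1-yl]propan-1-one
Conditions: t-BuLi (2.1 equiv), THF, −78 °C; 10, −78 → −20 °C; sat. aq. NH4Cl
Reagents that add atoms: none
Why: Bromine–lithium exchange gives an alkenyllithium held by chelation to the methoxymethyl oxygen, and its tetrahedral adduct with the N-methoxy-N-methylamide collapses only on work-up (Weinreb ketone synthesis); the stereocenters are not touched.

**Step 7**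
Reactants: 11 the ethyl ketone from step 6; 12 1-(1H-benzotriazol-1-yl)ethan-1-one
Product: 13 1-[(5R)-5-[(2S)-but-3-en-2-yl]-2-(methoxymethyl)-5-(triethylsilyloxy)cyclopent-1-en-1-yl]-2-methylbutane-1,3-dione
Conditions: MgBr2·OEt2, i-Pr2NEt, CH2Cl2, rt
Reagents that add atoms: none
Why: Soft enolisation of the only enolisable ketone as its magnesium enolate and C-acylation by the acylbenzotriazole (crossed Claisen acylation) give the 2-methyl-1,3-diketone, whose methine is a labile centre that is defined only in the key step.

**Step 8**
Reactants: 13 the diketone from step 7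
Product: 14 1-[(5R)-2-(methoxymethyl)-5-[(2R)-3-oxobutan-2-yl]-5-(triethylsilyloxy)cyclopent-1-en-1-yl]-2-methylbutane-1,3-dione
Conditions: PdCl2 (10 mol%), CuCl, O2 (1 atm), DMF/H2O (7:1), rt
Reagents that add atoms: water, O
Why: Tsuji–Wacker oxidation, in which Markovnikov hydroxypalladation of the terminal alkene and β-hydride elimination give the methyl ketone while the tetrasubstituted, acyl-bearing ring alkene stays inert; no new stereocenter arises and the descriptor of the methyl-bearing carbon changes only because of priorities.

**Step 9**
Reactants: 14 the methyl ketone from step 8; 15 N,N'-dimethoxy-N,N'-dimethylethanediamide; 16 isopropylmagnesium chloride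
Product: 19 (5R,10R)-2-(methoxymethyl)-10-methyl-1-(2-methyl-3-oxobutanoyl)-7-(2-methylpropanoyl)-6-oxaspiro[4.5]deca-1,7-dien-9-one, via silyl-protected triketone 17 (not isolated), via hydroxy triketone 18 (not isolated)
Conditions: LiN(i-Pr)2 (2.2 equiv), THF, −78 °C; 15, −78 → −40 °C; 16, −40 → 0 °C; then 3 M HCl, THF, 0 °C → rt
Reagents that add atoms: none
Why: Kinetic deprotonation gives the CH3 enolate of the methyl ketone beside the unreactive diketonate, this enolate is acylated by one amide of the bis-Weinreb oxalamide and the Grignard reagent adds to the second amide with the tetrahedral intermediates preventing over-addition (sequential Weinreb acylation to an unsymmetrical 1,2-diketone), and acid then removes the silyl group, lets the tertiary hydroxyl close onto the most electrophilic ketone (that of the vicinal dicarbonyl) and dehydrates the hemiketal to the vinylogous ester (δ-hydroxy-β-diketone to dihydropyranone cyclodehydration); existing stereocenters are not touched.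

**Step 10**
Reactants: 19 the spiro dihydropyranone from step 9
Product: 21 tetracyclic trione (the target with its secondary alcohol at the ketone level), via Michael adduct 20 (not isolated)
Conditions: DBU (1.5 equiv), 4 Å molecular sieves, MeCN, rt → 60 °C
Reagents that add atoms: none
Why: DBU deprotonates the 2-methyl-1,3-diketone and its central carbon adds to C-7 of the dihydropyranone, the β-carbon of the vinylogous ester made more electrophilic by the isobutyryl group, to give triketone 20, whose acetyl CH3 then adds to the isobutyryl ketone and the aldol loses water to the cyclopentenone. The closest known reaction types are the intramolecular Michael addition of 1,3-dicarbonyl compounds to 2-acyl-4-pyranone and chromone-2-carboxylate acceptors and the base-mediated 1,4-diketone to cyclopentenone aldol condensation. The oxa-bridged six-membered ring closes 6-exo-trig, which completes the eight-membered ring B as the carbocyclic perimeter of the 9-oxabicyclo[3.3.1]nonane, and ring C closes by 5-(enolendo)-exo-trig aldol addition followed by E1cB dehydration. The ether-bearing quaternary carbon is set by the tether, because the diketone hangs from the ring-A carbon on the spiro centre and can reach only the pyranone face syn to that carbon; the methyl-bearing quaternary carbon is set by the cis ring fusion that the irreversible aldol closure demands, the epimeric adduct returning by retro-Michael reaction. The step needs attack at C-7 and not at C-8, C- and not O-alkylation, and condensation of the acetyl group with the isobutyryl ketone and not with the C-9 ketone; the six- against seven-membered ring, the reversibility of the O-adduct and the fact that only the cyclopentenone can dehydrate (the other ketol would need a bridgehead alkene) secure these, while molecular sieves keep hydroxide from cleaving the non-enolisable diketone.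

**Step 11**
Reactants: 21 tetracyclic trione
Product: 22 alterbrassicicene C
Conditions: NaBH4, MeOH/CH2Cl2 (1:1), −78 °C; sat. aq. NH4Cl
Reagents that add atoms: none
Why: NaBH4 at low temperature reduces the only unconjugated and least hindered ketone (chemoselective 1,2-reduction), and hydride arrives on the exo face, away from the three-carbon bridge that covers the axial face, so the new alcohol is axial and cis to the neighbouring methyl as in the target.

**Compound list**
1 | 3-ethoxycyclopent-2-en-1-one | CCOC1=CC(=O)CC1 | starting material
2 | tributyl(methoxymethyl)stannane | CCCC[Sn](CCCC)(CCCC)COC | starting material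
3 | 3-(methoxymethyl)cyclopent-2-en-1-one | COCC1=CC(=O)CC1 | intermediate
4 | 2-bromo-3-(methoxymethyl)cyclopent-2-en-1-one | COCC1=C(Br)C(=O)CC1 | intermediate
5 | (Z)-but-2-ene | C/C=C\C | starting material
6 | tripropan-2-yl borate | CC(C)OB(OC(C)C)OC(C)C | starting material
7 | dipropan-2-yl [(2Z)-but-2-en-1-yl]boronate | C/C=C\CB(OC(C)C)OC(C)C | intermediate
8 | (1R)-2-bromo-1-[(2S)-but-3-en-2-yl]-3-(methoxymethyl)cyclopent-2-en-1-ol | COCC1=C(Br)[C@](O)([C@@H](C)C=C)CC1 | intermediate
9 | {[(1R)-2-bromo-1-[(2S)-but-3-en-2-yl]-3-(methoxymethyl)cyclopent-2-en-1-yl]oxy}(triethyl)silane | COCC1=C(Br)[C@](O[Si](CC)(CC)CC)([C@@H](C)C=C)CC1 | intermediate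
10 | N-methoxy-N-methylpropanamide | CCC(=O)N(C)OC | starting material
11 | 1-[(5R)-5-[(2S)-but-3-en-2-yl]-2-(methoxymethyl)-5-(triethylsilyloxy)cyclopent-1-en-1-yl]propan-1-one | COCC1=C(C(=O)CC)[C@](O[Si](CC)(CC)CC)([C@@H](C)C=C)CC1 | intermediate
12 | 1-(1H-benzotriazol-1-yl)ethan-1-one | CC(=O)n1nnc2ccccc12 | starting material
13 | 1-[(5R)-5-[(2S)-but-3-en-2-yl]-2-(methoxymethyl)-5-(triethylsilyloxy)cyclopent-1-en-1-yl]-2-methylbutane-1,3-dione (diketone methine unassigned) | COCC1=C(C(=O)C(C)C(C)=O)[C@](O[Si](CC)(CC)CC)([C@@H](C)C=C)CC1 | intermediate
14 | 1-[(5R)-2-(methoxymethyl)-5-[(2R)-3-oxobutan-2-yl]-5-(triethylsilyloxy)cyclopent-1-en-1-yl]-2-methylbutane-1,3-dione | COCC1=C(C(=O)C(C)C(C)=O)[C@](O[Si](CC)(CC)CC)([C@@H](C)C(C)=O)CC1 | intermediate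
15 | N,N'-dimethoxy-N,N'-dimethylethanediamide | CON(C)C(=O)C(=O)N(C)OC | starting material
16 | isopropylmagnesium chloride | CC(C)[Mg]Cl | starting material
17 | 1-[(5R)-2-(methoxymethyl)-5-[(2R)-7-methyl-3,5,6-trioxooctan-2-yl]-5-(triethylsilyloxy)cyclopent-1-en-1-yl]-2-methylbutane-1,3-dione | COCC1=C(C(=O)C(C)C(C)=O)[C@](O[Si](CC)(CC)CC)([C@@H](C)C(=O)CC(=O)C(=O)C(C)C)CC1 | intermediate (not isolated)
18 | 1-[(5R)-5-hydroxy-2-(methoxymethyl)-5-[(2R)-7-methyl-3,5,6-trioxooctan-2-yl]cyclopent-1-en-1-yl]-2-methylbutane-1,3-dione | COCC1=C(C(=O)C(C)C(C)=O)[C@](O)([C@@H](C)C(=O)CC(=O)C(=O)C(C)C)CC1 | intermediate (not isolated)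
19 | (5R,10R)-2-(methoxymethyl)-10-methyl-1-(2-methyl-3-oxobutanoyl)-7-(2-methylpropanoyl)-6-oxaspiro[4.5]deca-1,7-dien-9-one | COCC1=C(C(=O)C(C)C(C)=O)[C@@]2(OC(C(=O)C(C)C)=CC(=O)[C@@H]2C)CC1 | intermediate
20 | Michael adduct: ring-A-fused 9-oxabicyclo[3.3.1]nonane triketone with acetyl and methyl on the new quaternary carbon and isobutyryl on the ether carbon, acetyl cis to isobutyryl | COCC1=C2C(=O)[C@@](C)(C(C)=O)[C@]3(C(=O)C(C)C)CC(=O)[C@H](C)[C@@]2(CC1)O3 | intermediate (not isolated)
21 | tetracyclic trione (alterbrassicicene C with its secondary alcohol as ketone) | COCC1=C2C(=O)[C@@]3(C)C(=O)C=C(C(C)C)[C@]34CC(=O)[C@H](C)[C@@]2(CC1)O4 | intermediate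
22 | alterbrassicicene C | COCC1=C2C(=O)[C@@]3(C)C(=O)C=C(C(C)C)[C@]34C[C@H](O)[C@H](C)[C@@]2(CC1)O4 | target

**Count.** Total steps: 11. Longest linear sequence: 10 steps (steps 1, 2 and 4 to 11, from 3-ethoxycyclopent-2-en-1-one); step 3 prepares the crotylboronate in a side branch.

**Steps most likely to fail**

1. Step 10 (key cascade). What may go wrong:
   - the conjugate addition stays on the side of the open diketone through retro-Michael reversal or O- instead of C-attack;
   - the acetyl methyl adds to the ring ketone liberated from the vinylogous ester;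
   - the methyl-bearing carbon next to that ketone epimerises under base;
   - adventitious hydroxide cleaves the non-enolisable 1,3-diketone.

   Fallback, from 19 back to 21: the two bond formations are separated and carried by silicon instead of an amidine base. N,O-Bis(trimethylsilyl)acetamide in CH2Cl2 at rt converts 19 into the trimethylsilyl enol ether of its side-chain diketone F1. Me3SiOTf (10 mol%) in CH2Cl2 at −78 °C then triggers a Mukaiyama–Michael addition to the silyloxypyrylium-activated pyranone and passes the silyl group to the new enolate, giving the Michael adduct as its silyl enol ether F2. In F2 the ring ketone is masked, so it can neither epimerise its neighbour nor accept the aldol. LiN(SiMe3)2 in THF (−78 → 0 °C) closes ring C, and 1 M HCl dehydrates the aldol and removes the silyl group to reach 21.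

2. Step 9. What may go wrong:
   - incomplete acylation of the ketone enolate by the amide electrophile, or acylation at the wrong enolate;
   - addition of the Grignard reagent to a ketone that is not held as an enolate;
   - closure of the freed tertiary hydroxyl onto the side-chain diketone instead of the vicinal dicarbonyl.

   Fallback, from 14 back to 19: a Claisen condensation with a preformed five-carbon acyl unit replaces the two additions to the oxalyl unit. Commercial methyl 3-methyl-2-oxobutanoate is ketalised (HC(OMe)3, MeOH, H2SO4 cat., reflux) to methyl 2,2-dimethoxy-3-methylbutanoate F3. The dianion of 14 (LiN(i-Pr)2, THF, −78 °C) is acylated by F3 (−78 → 0 °C) to the silyl-protected triketone monoketal F4, isolated after mild work-up. CF3CO2H/H2O (9:1) in CH2Cl2 at rt then removes the silyl group, closes and dehydrates the hemiketal and hydrolyses the ketal to give 19.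

3. Step 4. What may go wrong:
   - poor facial selectivity at the cyclic ketone, giving low enantiomeric purity;
   - loss of the syn relationship if the two α-carbons of the ketone are not told apart in the chair transition state;
   - geometric isomerisation of the crotyl reagent before transfer.

   Fallback, from 4 back to 8: the two stereocenters are set by asymmetric epoxidation and stereospecific epoxide opening. Wittig ethylidenation of 4 (ethyltriphenylphosphonium bromide, KOt-Bu, THF, 0 °C) gives (5E)-1-bromo-5-ethylidene-2-(methoxymethyl)cyclopent-1-ene F5, with the methyl away from bromine. Shi epoxidation of the more electron-rich exocyclic alkene (fructose-derived ketone catalyst of the enantiomeric series that delivers oxygen to the required face, KHSO5, K2CO3, MeCN/aqueous buffer, 0 °C) gives (2S,3R)-4-bromo-5-(methoxymethyl)-2-methyl-1-oxaspiro[2.4]hept-4-ene F6. CH2=CHMgBr with CuI (10 mol%) in THF at −40 °C opens F6 at the secondary carbon with inversion to give 8.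

**Further compounds**
F1 | step 10 | trimethylsilyl enol ether of 19 at the side-chain diketone (mixture of enol ether isomers) | COCC1=C(C(=O)C(C)=C(C)O[Si](C)(C)C)[C@@]2(OC(C(=O)C(C)C)=CC(=O)[C@@H]2C)CC1
F2 | step 10 | Michael adduct as its trimethylsilyl enol ether at the ring ketone | COCC1=C2C(=O)[C@@](C)(C(C)=O)[C@]3(C(=O)C(C)C)C=C(O[Si](C)(C)C)[C@H](C)[C@@]2(CC1)O3
F3 | step 9 | methyl 2,2-dimethoxy-3-methylbutanoate | COC(=O)C(OC)(OC)C(C)C
F4 | step 9 | 1-[(5R)-5-[(2R)-6,6-dimethoxy-7-methyl-3,5-dioxooctan-2-yl]-2-(methoxymethyl)-5-(triethylsilyloxy)cyclopent-1-en-1-yl]-2-methylbutane-1,3-dione | COCC1=C(C(=O)C(C)C(C)=O)[C@](O[Si](CC)(CC)CC)([C@@H](C)C(=O)CC(=O)C(OC)(OC)C(C)C)CC1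
F5 | step 4 | (5E)-1-bromo-5-ethylidene-2-(methoxymethyl)cyclopent-1-ene | COCC1=C(Br)/C(=C/C)CC1
F6 | step 4 | (2S,3R)-4-bromo-5-(methoxymethyl)-2-methyl-1-oxaspiro[2.4]hept-4-ene | COCC1=C(Br)[C@]2(CC1)O[C@H]2C
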